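The data were computed for an exercise; the scatter is artificial.

You cannot read the number of chains from these runs. Their columns hold monomer in chains and free monomer, while the average length divides the first by a count they do not show. So bracket that count by hand.

| setting | Monday's | Thursday's | Sunday's | delta | zeta |
|---|---|---|---|---|---|
| free monomer | 0.18 M | 0.18 M | 0.090 M | 0.18 M | 0.18 M |
| protic impurity | 3.6 mM | 3.6 mM | 3.6 mM | 3.60 mM | 3.60 mM |
| initiator | 3.2 mol% | 3.2 mol% | 3.2 mol% | 3.2 mol% | 3.2 mol% |
| stray impurity | 0.94 mM | 2.1 mM | 1.4 mM | 1.4 mM | 1.4 mM |
| remark | run made earlier | run made earlier | run made earlier |  |  |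
| time |  |  |  | 3.0 d | 1.5 d |

| run | time / d | monomer in chains / % | free monomer / % |
|---|---|---|---|
| Monday's | 0.500 | 9.7 | 88.1 |
| Monday's | 1.04 | 21.7 | 76.3 |
| Monday's | 1.67 | 29.7 | 67.6 |
| Monday's | 2.08 | 35.4 | 62.0 |
| Monday's | 2.50 | 39.5 | 58.4 |
| Monday's | 3.00 | 43.7 | 54.5 |
| Monday's | 4.00 | 49.4 | 47.1 |
| Thursday's | 0.208 | 2.5 | 95.8 |
| Thursday's | 0.500 | 7.4 | 90.3 |
| Thursday's | 1.04 | 17.0 | 80.5 |
| Thursday's | 1.67 | 25.1 | 72.5 |
| Thursday's | 2.00 | 29.2 | 69.3 |
| Thursday's | 3.00 | 38.7 | 59.8 |
| Thursday's | 4.00 | 43.5 | 53.8 |
| Sunday's | 0.250 | 1.5 | 95.2 |
| Sunday's | 0.500 | 2.8 | 94.0 |
| Sunday's | 1.04 | 4.6 | 91.7 |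
| Sunday's | 2.08 | 9.4 | 87.8 |
| Sunday's | 4.00 | 16.8 | 79.6 |

(standard deviation of a reading: 0.5 percentage points)

- which of the two ends with the longer chains by the average number of monomer units in a chain (chains begun, living or dead) ("neither" if they lie within 10%) (delta / zeta / neither)
- average number of monomer units in a chain (chains begun, living or dead) at the end, delta
- average number of monomer units in a chain (chains begun, living or dead) at the end, zeta

- the average divides the monomer in chains by the number of chains begun, living and dead together
- the earlier runs were read with a standard deviation of 0.5 percentage points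
- reactions considered so far: free monomer + initiator -> living end + monomer in chains; free monomer + living end -> monomer in chains + living end; monomer in chains + living end -> free monomer + living end; initiator + stray impurity -> spent initiator A; 2 living end -> dead end B; protic impurity + free monomer -> quenched substrate
- the earlier runs do not show the number of chains; that part of a forecast is a guess

Take delta. Interpolating on stray impurity between Monday's and Thursday's readings at 3.00 d gives monomer in chains of 41.7%, or 75.1 mM. The initiator charged is 5.76 mM. If every initiator began a chain, the length would be 13.0, and that is the bound from below.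

The stray impurity is the limiting reagent of the side reaction, since its charge is smaller than the initiator's, and it spends one initiator each. Once the initiator has reacted, the count of chains begun is therefore the initiator charged minus the stray impurity charged, 4.36 mM. Living and dead chains both stay in that count. The bound from above is 17.2.

Which edge holds? At 1.04 d, Monday's run reads more monomer in chains than Thursday's, by a read ratio of 1.28, though both charged the same initiator. The same subtraction gives a ratio of counts of 1.32. I commit to the top edge for delta. Zeta has the same charge and stops at half the time, so with about the same count and the readings of both runs still climbing there, I expect delta to end longer.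

The forecast says delta, with 17.5 for delta and 11 for zeta, reasoning “So about 4.3 mM of chains begin within a few tenths of a day”. Its delta value stands just above my top edge.

The flask gives delta, with 17.2 for delta and 11.0 for zeta.

    free monomer + initiator → living end + monomer in chains (k = 0.960 /M/h)
    free monomer + living end → monomer in chains + living end, rate k2*[living end]*[free monomer] (k = 3.60 /M/h)
    monomer in chains + living end → free monomer + living end, rate k3*[living end] as long as [monomer in chains] is above zero (k = 0.170 /h)
    initiator + stray impurity → spent initiator A (k = 5100 /M/h)
    2 living end → dead end B (k = 0.980 /M/h)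
    protic impurity + free monomer → quenched substrate (k = 3.90 /M/h)

At 3.00 d, delta holds 0.00140 M of spent initiator A, and its stray impurity stands at 0%. At its end, 1.50 d, zeta's 26.5% of monomer in chains, divided by the count of 4.36 mM, gives 10.9 against the computed 11.0.

Now take the neighbour of delta charged with 3.5 × 10⁻⁴ M of stray impurity, read at the same time. The subtraction gives 5.41 mM chains begun, so its 46.4% of monomer in chains gives 15.4. The computed result is 15.4.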